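**Retrosynthetic overview** (target numbered as a tricyclo[5.4.0.0^2,8]undecane: C11 ketone, C3 angelate, C6 bears CH3 and CH2O‑tiglate, methyls on C2 and C9)
1. Angelate: last‑step mixed‑anhydride acylation of the C3 carbinol; the primary tiglate is put on in step 2 and serves as the only O‑protecting group.
2. Seven‑membered ring (formed last): ring‑closing metathesis at C4=C5 of a divinyl carbinol, then OH‑directed hydrogenation; the C3 carbinol comes from vinyl addition to a neopentyl aldehyde.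
3. Cyclobutane (C1–C2 bond, quaternary C2; key step, formed second): the two α‑carbons of a 1,4‑keto aldehyde are joined by turning the ketone enol silane into an electrophilic enolonium (aryl‑λ3‑iodane) that is captured by the tethered aldehyde enol ether.
4. Six‑membered ring (formed first): catalytic asymmetric Diels–Alder of a 2‑silyloxy diene with (E)‑pent‑3‑en‑2‑one, which sets C7, C8, C9 and delivers the enol silane regiospecifically.
5. Quaternary C6: Pd‑catalysed asymmetric allylic alkylation of isoprene monoepoxide with nitromethane, then Nef and Wittig reactions to the diene.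

Assumption: the chiral ligand in step 1 and the auxiliary in the fallback to step 6 induce in the sense written; if one does not, its mirror‑image form is used. The enantiomer of the chiral Lewis acid in step 6 is chosen so that 12 is formed.

**Step 1**
Reactants: 1 2‑methyl‑2‑vinyloxirane (racemic isoprene monoepoxide); 2 nitromethane
Product: 3 (2S)‑2‑methyl‑2‑(nitromethyl)but‑3‑en‑1‑ol
Conditions: Pd2(dba)3·CHCl3 (1 mol %), (S,S)‑DACH‑phenyl Trost ligand (3 mol %), CH3NO2 (5 equiv), CH2Cl2, rt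
Reagents that add atoms: nitromethane, C[N+](=O)[O-]
Why: Pd‑catalysed dynamic kinetic asymmetric allylic alkylation: both epoxide enantiomers ionise to interconverting π‑allyl palladium alkoxides, the alkoxide deprotonates nitromethane, and the ligand pocket delivers the nitronate to the tertiary allyl terminus, creating the quaternary centre (S).

**Step 2**
Reactants: 3 (2S)‑2‑methyl‑2‑(nitromethyl)but‑3‑en‑1‑ol; 4 (2E)‑2‑methylbut‑2‑enoyl chloride (tigloyl chloride)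
Product: 5 [(2S)‑2‑methyl‑2‑(nitromethyl)but‑3‑en‑1‑yl] (2E)‑2‑methylbut‑2‑enoate
Conditions: pyridine (2 equiv), DMAP (5 mol %), CH2Cl2, 0 °C → rt
Reagents that add atoms: tigloyl chloride, C/C=C(\C)C(Cl)=O
Why: Simple O‑acylation of the primary alcohol; the tiglate of the target is installed now and doubles as a non‑participating protecting group for the rest of the route.

**Step 3**
Reactants: 5 [(2S)‑2‑methyl‑2‑(nitromethyl)but‑3‑en‑1‑yl] (2E)‑2‑methylbut‑2‑enoate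
Product: 7 [(2R)‑2‑formyl‑2‑methylbut‑3‑en‑1‑yl] (2E)‑2‑methylbut‑2‑enoate, via lithium nitronate 6 (not isolated)
Conditions: LiN(SiMe3)2 (1.05 equiv), THF, −78 °C; then added to aq TiCl3 (4.5 equiv)/NH4OAc (pH 5–6), THF, 0 °C → rt
Reagents that add atoms: water, O
Why: Reductive Nef reaction (McMurry variant): TiCl3 reduces the nitronate to the imine, which hydrolyses to the non‑enolisable α‑quaternary aldehyde; the buffered medium spares the ester and both alkenes, and the stereocentre is untouched (the descriptor changes only through priorities).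

**Step 4**
Reactants: 7 [(2R)‑2‑formyl‑2‑methylbut‑3‑en‑1‑yl] (2E)‑2‑methylbut‑2‑enoate; 8 1‑(triphenyl‑λ5‑phosphanylidene)propan‑2‑one
Product: 9 [(2S,3E)‑2‑ethenyl‑2‑methyl‑5‑oxohex‑3‑en‑1‑yl] (2E)‑2‑methylbut‑2‑enoate
Conditions: toluene, 100 °C, 24 h
Reagents that add atoms: 1‑(triphenyl‑λ5‑phosphanylidene)propan‑2‑one, CC(=O)C=P(c1ccccc1)(c1ccccc1)c1ccccc1
Why: Wittig olefination with a stabilised ylide gives the (E)‑enone.

**Step 5**
Reactants: 9 [(2S,3E)‑2‑ethenyl‑2‑methyl‑5‑oxohex‑3‑en‑1‑yl] (2E)‑2‑methylbut‑2‑enoate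
Product: 10 [(2S,3E)‑5‑(tert‑butyldimethylsilyloxy)‑2‑ethenyl‑2‑methylhexa‑3,5‑dien‑1‑yl] (2E)‑2‑methylbut‑2‑enoate
Conditions: TBSOTf (1.2 equiv), Et3N (1.6 equiv), CH2Cl2, 0 °C
Reagents that add atoms: tert‑butyldimethylsilyl trifluoromethanesulfonate, CC(C)(C)[Si](C)(C)OS(=O)(=O)C(F)(F)F
Why: Soft enolisation and O‑silylation of the methyl ketone; the γ‑carbon is quaternary, so only the 2‑silyloxy‑1,3‑diene can form.

**Step 6**
Reactants: 10 [(2S,3E)‑5‑(tert‑butyldimethylsilyloxy)‑2‑ethenyl‑2‑methylhexa‑3,5‑dien‑1‑yl] (2E)‑2‑methylbut‑2‑enoate; 11 (3E)‑pent‑3‑en‑2‑one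
Product: 12 [(2S)‑2‑[(1R,5R,6S)‑6‑acetyl‑3‑(tert‑butyldimethylsilyloxy)‑5‑methylcyclohex‑2‑en‑1‑yl]‑2‑methylbut‑3‑en‑1‑yl] (2E)‑2‑methylbut‑2‑enoate
Conditions: cationic oxazaborolidine from α,α‑diphenylprolinol (the enantiomer that delivers 12), o‑tolylboronic acid and HN(SO2CF3)2 (20 mol %), 11 (1.5 equiv), CH2Cl2, −78 → −20 °C; Et3N quench
Reagents that add atoms: (3E)‑pent‑3‑en‑2‑one, C/C=C/C(C)=O
Why: Catalytic enantioselective Diels–Alder reaction: the silyloxy group (para) and the terminal alkyl group (ortho) direct the diene CH2 terminus to the enone β‑carbon, the endo transition state puts the acetyl cis to the quaternary side chain, the (E)‑dienophile puts the methyl trans to the acetyl, and the chiral Lewis acid selects the enone face and so fixes the absolute configuration of the three new ring stereocentres (the planar diene means the existing quaternary centre only selects a rotamer).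

**Step 7**
Reactants: 12 [(2S)‑2‑[(1R,5R,6S)‑6‑acetyl‑3‑(tert‑butyldimethylsilyloxy)‑5‑methylcyclohex‑2‑en‑1‑yl]‑2‑methylbut‑3‑en‑1‑yl] (2E)‑2‑methylbut‑2‑enoate; 13 (methoxymethyl)triphenylphosphonium chloride
Product: 14 [(2S)‑2‑[(1S,5R,6S)‑3‑(tert‑butyldimethylsilyloxy)‑6‑(1‑methoxyprop‑1‑en‑2‑yl)‑5‑methylcyclohex‑2‑en‑1‑yl]‑2‑methylbut‑3‑en‑1‑yl] (2E)‑2‑methylbut‑2‑enoate (E/Z mixture at the enol ether)
Conditions: 13 (2.0 equiv), KN(SiMe3)2 (1.9 equiv), THF, 0 °C; then 12, −78 → 0 °C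
Reagents that add atoms: (methoxymethyl)triphenylphosphonium chloride, COC[P+](c1ccccc1)(c1ccccc1)c1ccccc1.[Cl-]
Why: Wittig methoxymethylenation homologates the methyl ketone to an aldehyde enol ether whose β‑carbon is the future quaternary cyclobutane carbon; low temperature and the hindered α‑CH limit epimerisation next to the ketone, and no stereocentre is created (the ring descriptor at C1 changes only through priorities).

**Step 8**
Reactants: 14 [(2S)‑2‑[(1S,5R,6S)‑3‑(tert‑butyldimethylsilyloxy)‑6‑(1‑methoxyprop‑1‑en‑2‑yl)‑5‑methylcyclohex‑2‑en‑1‑yl]‑2‑methylbut‑3‑en‑1‑yl] (2E)‑2‑methylbut‑2‑enoate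
Product: 17 [(2S)‑2‑[(1R,4R,5S,6R,7S)‑6‑formyl‑4,6‑dimethyl‑2‑oxobicyclo[3.1.1]heptan‑7‑yl]‑2‑methylbut‑3‑en‑1‑yl] (2E)‑2‑methylbut‑2‑enoate, via O‑iodanyl enolonium 15 (not isolated), via acetoxy methyl acetal 16 (not isolated)
Conditions: PhI(OAc)2 (1.1 equiv), BF3·OEt2 (1.5 equiv), 2,6‑di‑tert‑butyl‑4‑methylpyridine (0.5 equiv), CH2Cl2, −78 °C, slow addition of 14 (0.01 M); aq NaHCO3, 0 °C → rt
Reagents that add atoms: water, O; (diacetoxyiodo)benzene, CC(=O)O[I](OC(C)=O)c1ccccc1 (its atoms stay only in 15 and 16)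
Why: Proposed new method: BF3‑activated PhI(OAc)2 replaces silicon by trivalent iodine at the enol oxygen and so makes the ketone α‑carbon (ring C2 of 14) electrophilic; in the conformer with the quaternary side chain pseudo‑equatorial the enol ether on C6 is axial and 1,3‑related to C2, so its nucleophilic β‑carbon attacks C2 on that face in an SN2'‑type displacement of iodobenzene, closing the cyclobutane with the only possible bridgehead configurations (C1 and C5 of 17) and setting the quaternary centre (6R) from the rotamer that places the small methyl, not the longer methoxyvinyl terminus, over the six‑membered ring; the oxocarbenium ion is capped by acetate and hydrolysed to the aldehyde on work‑up; the closest known reaction types are cross‑coupling of silyl enol ethers through PhI(OAc)2/BF3‑derived enolonium species to 1,4‑dicarbonyls, oxidative addition of silyl enol ethers to alkyl enol ethers, and cyclobutane closure by 1,3‑diaxial enolate alkylation in bicyclo[3.1.1]heptanone synthesis.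

**Step 9**
Reactants: 17 [(2S)‑2‑[(1R,4R,5S,6R,7S)‑6‑formyl‑4,6‑dimethyl‑2‑oxobicyclo[3.1.1]heptan‑7‑yl]‑2‑methylbut‑3‑en‑1‑yl] (2E)‑2‑methylbut‑2‑enoate; 18 vinylmagnesium bromide
Product: 19 [(2S)‑2‑[(1R,4R,5S,6R,7S)‑6‑[(1R)‑1‑hydroxyprop‑2‑en‑1‑yl]‑4,6‑dimethyl‑2‑oxobicyclo[3.1.1]heptan‑7‑yl]‑2‑methylbut‑3‑en‑1‑yl] (2E)‑2‑methylbut‑2‑enoate
Conditions: CH2=CHMgBr (1.3 equiv), THF, −78 °C; aq NH4Cl
Reagents that add atoms: vinylmagnesium bromide, C=C[Mg]Br
Why: Chemoselective Grignard 1,2‑addition (aldehyde far faster than the ketone or the hindered conjugated ester at −78 °C); by the polar Felkin–Anh model the nucleophile comes in anti to the C6–C1 bond (the one carrying the acyl group) and past the C6 methyl, which gives the (1R) carbinol, with any minor epimer removed by chromatography.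

**Step 10**
Reactants: 19 [(2S)‑2‑[(1R,4R,5S,6R,7S)‑6‑[(1R)‑1‑hydroxyprop‑2‑en‑1‑yl]‑4,6‑dimethyl‑2‑oxobicyclo[3.1.1]heptan‑7‑yl]‑2‑methylbut‑3‑en‑1‑yl] (2E)‑2‑methylbut‑2‑enoate
Product: 20 [(1R,2R,3R,6S,7S,8S,9R)‑3‑hydroxy‑2,6,9‑trimethyl‑11‑oxotricyclo[5.4.0.0^2,8]undec‑4‑en‑6‑yl]methyl (2E)‑2‑methylbut‑2‑enoate
Conditions: second‑generation Hoveyda–Grubbs catalyst, RuCl2(H2IMes)(=CH‑C6H4‑2‑OiPr) (8 mol %), toluene (0.005 M), 80 °C
Reagents that add atoms: none
Why: Ring‑closing metathesis: both vinyl groups sit on the cyclobutane face away from the three‑carbon bridge, so the cis‑cycloheptene closes readily; the trisubstituted tiglate alkene is inert and no stereocentre is touched.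

**Step 11**
Reactants: 20 [(1R,2R,3R,6S,7S,8S,9R)‑3‑hydroxy‑2,6,9‑trimethyl‑11‑oxotricyclo[5.4.0.0^2,8]undec‑4‑en‑6‑yl]methyl (2E)‑2‑methylbut‑2‑enoate
Product: 21 [(1R,2R,3R,6S,7S,8S,9R)‑3‑hydroxy‑2,6,9‑trimethyl‑11‑oxotricyclo[5.4.0.0^2,8]undecan‑6‑yl]methyl (2E)‑2‑methylbut‑2‑enoate
Conditions: H2 (1 atm), [Ir(cod)(PCy3)(py)]PF6 (5 mol %), CH2Cl2, rt
Reagents that add atoms: none
Why: Hydroxyl‑directed homogeneous hydrogenation: the cationic iridium catalyst binds the allylic OH and reduces the neighbouring cis‑disubstituted alkene, while the undirected trisubstituted conjugated tiglate and the ketone are left.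

**Step 12**
Reactants: 21 [(1R,2R,3R,6S,7S,8S,9R)‑3‑hydroxy‑2,6,9‑trimethyl‑11‑oxotricyclo[5.4.0.0^2,8]undecan‑6‑yl]methyl (2E)‑2‑methylbut‑2‑enoate; 22 angelic acid
Product: 24 [(1R,2R,3R,6S,7S,8S,9R)‑2,6,9‑trimethyl‑3‑{[(2Z)‑2‑methylbut‑2‑enoyl]oxy}‑11‑oxotricyclo[5.4.0.0^2,8]undecan‑6‑yl]methyl (2E)‑2‑methylbut‑2‑enoate (CNP0276938.2), via mixed anhydride 23 (not isolated)
Conditions: angelic acid (4 equiv), 2,4,6‑trichlorobenzoyl chloride (4 equiv), Et3N (5 equiv), toluene, rt, 2 h; then 21, 80 °C, 24 h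
Reagents that add atoms: angelic acid, C/C=C(/C)C(=O)O; 2,4,6‑trichlorobenzoyl chloride, O=C(Cl)c1c(Cl)cc(Cl)cc1Cl (its atoms stay only in 23)
Why: Yamaguchi‑type esterification through the mixed anhydride without DMAP acylates the hindered secondary alcohol with retention at the carbinol and without Z to E isomerisation of the angelate.

**Compound list**
1 | 2‑methyl‑2‑vinyloxirane (racemic) | C=CC1(C)CO1 | starting material
2 | nitromethane | C[N+](=O)[O-] | starting material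
3 | (2S)‑2‑methyl‑2‑(nitromethyl)but‑3‑en‑1‑ol | C=C[C@](C)(CO)C[N+](=O)[O-] | intermediate
4 | (2E)‑2‑methylbut‑2‑enoyl chloride (tigloyl chloride) | C/C=C(\C)C(Cl)=O | starting material
5 | [(2S)‑2‑methyl‑2‑(nitromethyl)but‑3‑en‑1‑yl] (2E)‑2‑methylbut‑2‑enoate | C=C[C@](C)(COC(=O)/C(C)=C/C)C[N+](=O)[O-] | intermediate
6 | lithium nitronate of 5 | C=C[C@](C)(COC(=O)/C(C)=C/C)C=[N+]([O-])[O-].[Li+] | intermediate
7 | [(2R)‑2‑formyl‑2‑methylbut‑3‑en‑1‑yl] (2E)‑2‑methylbut‑2‑enoate | C=C[C@](C)(COC(=O)/C(C)=C/C)C=O | intermediate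
8 | 1‑(triphenyl‑λ5‑phosphanylidene)propan‑2‑one | CC(=O)C=P(c1ccccc1)(c1ccccc1)c1ccccc1 | starting material
9 | [(2S,3E)‑2‑ethenyl‑2‑methyl‑5‑oxohex‑3‑en‑1‑yl] (2E)‑2‑methylbut‑2‑enoate | C=C[C@](C)(COC(=O)/C(C)=C/C)/C=C/C(C)=O | intermediate
10 | [(2S,3E)‑5‑(tert‑butyldimethylsilyloxy)‑2‑ethenyl‑2‑methylhexa‑3,5‑dien‑1‑yl] (2E)‑2‑methylbut‑2‑enoate | C=C[C@](C)(COC(=O)/C(C)=C/C)/C=C/C(=C)O[Si](C)(C)C(C)(C)C | intermediate
11 | (3E)‑pent‑3‑en‑2‑one | C/C=C/C(C)=O | starting material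
12 | [(2S)‑2‑[(1R,5R,6S)‑6‑acetyl‑3‑(tert‑butyldimethylsilyloxy)‑5‑methylcyclohex‑2‑en‑1‑yl]‑2‑methylbut‑3‑en‑1‑yl] (2E)‑2‑methylbut‑2‑enoate | C=C[C@](C)(COC(=O)/C(C)=C/C)[C@@H]1C=C(O[Si](C)(C)C(C)(C)C)C[C@@H](C)[C@@H]1C(C)=O | intermediate
13 | (methoxymethyl)triphenylphosphonium chloride | COC[P+](c1ccccc1)(c1ccccc1)c1ccccc1.[Cl-] | starting material
14 | [(2S)‑2‑[(1S,5R,6S)‑3‑(tert‑butyldimethylsilyloxy)‑6‑(1‑methoxyprop‑1‑en‑2‑yl)‑5‑methylcyclohex‑2‑en‑1‑yl]‑2‑methylbut‑3‑en‑1‑yl] (2E)‑2‑methylbut‑2‑enoate (E/Z mixture) | C=C[C@](C)(COC(=O)/C(C)=C/C)[C@@H]1C=C(O[Si](C)(C)C(C)(C)C)C[C@@H](C)[C@@H]1C(C)=COC | intermediate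
15 | O‑[acetoxy(phenyl)‑λ3‑iodanyl] enol of the ring ketone (enolonium) | C=C[C@](C)(COC(=O)/C(C)=C/C)[C@@H]1C=C(O[I](OC(C)=O)c2ccccc2)C[C@@H](C)[C@@H]1C(C)=COC | intermediate
16 | acetoxy methyl acetal of aldehyde 17 (acetal carbon unassigned) | C=C[C@](C)(COC(=O)/C(C)=C/C)[C@H]1[C@@H]2[C@H](C)CC(=O)[C@H]1[C@@]2(C(OC)OC(C)=O)C | intermediate
17 | [(2S)‑2‑[(1R,4R,5S,6R,7S)‑6‑formyl‑4,6‑dimethyl‑2‑oxobicyclo[3.1.1]heptan‑7‑yl]‑2‑methylbut‑3‑en‑1‑yl] (2E)‑2‑methylbut‑2‑enoate | C=C[C@](C)(COC(=O)/C(C)=C/C)[C@H]1[C@@H]2[C@H](C)CC(=O)[C@H]1[C@@]2(C=O)C | intermediate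
18 | vinylmagnesium bromide | C=C[Mg]Br | starting material
19 | [(2S)‑2‑[(1R,4R,5S,6R,7S)‑6‑[(1R)‑1‑hydroxyprop‑2‑en‑1‑yl]‑4,6‑dimethyl‑2‑oxobicyclo[3.1.1]heptan‑7‑yl]‑2‑methylbut‑3‑en‑1‑yl] (2E)‑2‑methylbut‑2‑enoate | C=C[C@](C)(COC(=O)/C(C)=C/C)[C@H]1[C@@H]2[C@H](C)CC(=O)[C@H]1[C@@]2([C@H](O)C=C)C | intermediate
20 | [(1R,2R,3R,6S,7S,8S,9R)‑3‑hydroxy‑2,6,9‑trimethyl‑11‑oxotricyclo[5.4.0.0^2,8]undec‑4‑en‑6‑yl]methyl (2E)‑2‑methylbut‑2‑enoate | O[C@@H]1C=C[C@](C)(COC(=O)/C(C)=C/C)[C@H]2[C@@H]3[C@H](C)CC(=O)[C@H]2[C@@]31C | intermediate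
21 | [(1R,2R,3R,6S,7S,8S,9R)‑3‑hydroxy‑2,6,9‑trimethyl‑11‑oxotricyclo[5.4.0.0^2,8]undecan‑6‑yl]methyl (2E)‑2‑methylbut‑2‑enoate | O[C@@H]1CC[C@](C)(COC(=O)/C(C)=C/C)[C@H]2[C@@H]3[C@H](C)CC(=O)[C@H]2[C@@]31C | intermediate
22 | angelic acid, (2Z)‑2‑methylbut‑2‑enoic acid | C/C=C(/C)C(=O)O | starting material
23 | (2Z)‑2‑methylbut‑2‑enoic 2,4,6‑trichlorobenzoic anhydride | C/C=C(/C)C(=O)OC(=O)c1c(Cl)cc(Cl)cc1Cl | intermediate
24 | [(1R,2R,3R,6S,7S,8S,9R)‑2,6,9‑trimethyl‑3‑{[(2Z)‑2‑methylbut‑2‑enoyl]oxy}‑11‑oxotricyclo[5.4.0.0^2,8]undecan‑6‑yl]methyl (2E)‑2‑methylbut‑2‑enoate | C/C=C(/C)C(=O)O[C@@H]1CC[C@](C)(COC(=O)/C(C)=C/C)[C@H]2[C@@H]3[C@H](C)CC(=O)[C@H]2[C@@]31C | target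

**Step count and risks**
Total step count: 12. Longest linear sequence: 12 (one linear sequence from 1; all other inputs are commercial).

Steps most likely to fail:

Step 8 (cyclobutane closure). The iodane may attack the methyl enol ether instead of the silyl enol ether, acetate may cap the α‑carbon, four‑ring closure may be too slow, or the wrong rotamer may give the C6 epimer. The fallback sets out from 14 and comes back at 17. Anhydrous fluoride (Bu4N[Ph3SiF2], THF, −78 °C) unmasks only the silyl enol ether, and the ammonium enolate is iodinated in the same flask with I2 (1.0 equiv) to give the α‑iodo ketone F1, an isolable enolonium equivalent. AgBF4 with 2,6‑di‑tert‑butyl‑4‑methylpyridine (CH2Cl2, −40 °C) then ionises the C–I bond, the enol ether closes the four‑membered ring, and aqueous work‑up gives 17. Oxidation and C–C bond formation are thereby separated, so each can be tuned on its own.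

Step 6 (Diels–Alder). A β‑substituted acyclic enone and a diene with a quaternary terminus are both sluggish; Mukaiyama–Michael side products or poor endo/enantio‑control are possible. The fallback sets out from 10 and comes back at 12. Auxiliary control replaces catalyst control: Et2AlCl (1.4 equiv, CH2Cl2, −78 °C) with (4R)‑4‑benzyl‑3‑[(2E)‑but‑2‑enoyl]‑1,3‑oxazolidin‑2‑one (commercial, more reactive, strongly endo through the chelated imide) gives the N‑acyl oxazolidinone F2. AlMe3/MeNH(OMe)·HCl (CH2Cl2, 0 °C) converts it into the Weinreb amide F3, and MeMgBr (THF, −20 °C) gives methyl ketone 12.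

Step 9 (carbinol configuration). Facial selectivity at the neopentyl aldehyde is the least predictable stereochemical event of the route. The fallback sets out from 17 and comes back at 20. If the Grignard addition gives mainly the (1S)‑carbinol F4, it is cyclised as in step 10 to the 3‑epi allylic alcohol F5 and oxidised with MnO2 (CH2Cl2, rt; allylic alcohol only) to the enedione F6. LiN(SiMe3)2 (1.05 equiv, THF, −78 °C) converts the only enolisable ketone (C11) into the lithium enolate F7, which masks it. LiAlH(OtBu)3 (−78 → −20 °C) then reduces the enone carbonyl 1,2 from the face of the C6 methyl group, anti to the larger acyloxymethyl arm, and NH4Cl work‑up gives 20. The centre is then set by face selection on a cyclic ketone instead of by acyclic addition.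

**Further compounds**
F1 | step 8 | 2‑iodo ketone from 14 (silyl enol ether replaced by CH(I)–C=O; C–I epimers) | C=C[C@](C)(COC(=O)/C(C)=C/C)[C@@H]1C(I)C(=O)C[C@@H](C)[C@@H]1C(C)=COC
F2 | step 6 | imide analogue of 12 (acetyl replaced by (4R)‑4‑benzyl‑2‑oxo‑1,3‑oxazolidine‑3‑carbonyl) | C=C[C@](C)(COC(=O)/C(C)=C/C)[C@@H]1C=C(O[Si](C)(C)C(C)(C)C)C[C@@H](C)[C@@H]1C(=O)N2C(=O)OC[C@H]2Cc2ccccc2
F3 | step 6 | Weinreb amide analogue of 12 (acetyl replaced by N‑methoxy‑N‑methylcarbamoyl) | C=C[C@](C)(COC(=O)/C(C)=C/C)[C@@H]1C=C(O[Si](C)(C)C(C)(C)C)C[C@@H](C)[C@@H]1C(=O)N(C)OC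
F4 | step 9 | (1S)‑carbinol epimer of 19 | C=C[C@](C)(COC(=O)/C(C)=C/C)[C@H]1[C@@H]2[C@H](C)CC(=O)[C@H]1[C@@]2([C@@H](O)C=C)C
F5 | step 9 | [(1R,2R,3S,6S,7S,8S,9R)‑3‑hydroxy‑2,6,9‑trimethyl‑11‑oxotricyclo[5.4.0.0^2,8]undec‑4‑en‑6‑yl]methyl (2E)‑2‑methylbut‑2‑enoate | O[C@H]1C=C[C@](C)(COC(=O)/C(C)=C/C)[C@H]2[C@@H]3[C@H](C)CC(=O)[C@H]2[C@@]31C
F6 | step 9 | [(1R,2R,6S,7S,8S,9R)‑2,6,9‑trimethyl‑3,11‑dioxotricyclo[5.4.0.0^2,8]undec‑4‑en‑6‑yl]methyl (2E)‑2‑methylbut‑2‑enoate | O=C1C=C[C@](C)(COC(=O)/C(C)=C/C)[C@H]2[C@@H]3[C@H](C)CC(=O)[C@H]2[C@@]31C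
F7 | step 9 | lithium C11 enolate of F6 | O=C1C=C[C@](C)(COC(=O)/C(C)=C/C)[C@H]2[C@@H]3[C@H](C)C=C([O-])[C@H]2[C@@]31C.[Li+]
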